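**Plan**

1. Retrosynthesis (target in indene numbering: C1 Me; C2=C3 Et; C3a; C4 Me, CO2H; C5 Et, styryl; C6=C7 Et; C7a). The cyclohexene is not cut directly. Its C3a–C4 bond is opened and the carboxyl carbon is put back into the ring between C3a and C4 (Favorskii retron), which gives the bicyclic seven-ring α-bromo ketone 20.
2. In 20 the bonds C3a–C7a and C4–C5 are cut together ((4+3) retron: the C6=C7 alkene lies opposite the ring carbonyl), which gives open-chain dibromo ketone 18. Its chain is cut at C(=O)–C4 (carbenoid acylation), C3–C3a (Pd coupling), the styryl, C5=C6 and C7=C7a alkenes (olefinations) and C2=C3 (Stork–Zhao olefination), back to methyl (R)-3-hydroxy-2-methylpropanoate.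
3. Forward: the chain is joined in steps 1–10; step 11 closes the cyclopentene and the cycloheptenone in one operation; step 12 contracts the seven-membered ring to the cyclohexene and turns the ring carbonyl into the CO2H group.
4. Stereochemistry: C1 comes from the starting ester. C7a, C5 and the C4–Br centre come from the suprafacial (4+3) addition, under control of C1 (allylic strain) and of the diene and cation geometries. C4 is then set by inversion and C3a by protonation in step 12.
5. Enabling feature: the CO2H carbon sits on C4 next to C3a, and C3a–H is allylic to the C2=C3 alkene of the five-membered ring. A carbonyl carbon placed between C3a and C4 therefore serves first as the centre of an oxyallyl unit and then leaves the ring as the acid, with the alkene directing the opening.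

Key step: step 12

Remark: atoms are numbered as in the target in all intermediates; 10 and 15 are taken as purchasable; the C3a configuration of 20 is drawn as the model predicts but is immaterial, because step 12 re-forms this centre.

**Step 1**
Reactants: 1 methyl (2R)-3-hydroxy-2-methylpropanoate; 2 tert-butyl(chloro)dimethylsilane
Product: 3 methyl (2R)-3-[(tert-butyldimethylsilyl)oxy]-2-methylpropanoate
Conditions: imidazole, CH2Cl2, 0 °C → rt
Reagents that add atoms: tert-butyl(chloro)dimethylsilane CC(C)(C)[Si](C)(C)Cl
Why: Imidazole-assisted silyl ether formation masks the primary alcohol (the later C7a terminus) and leaves the stereocentre untouched.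

**Step 2**
Reactants: 3 methyl (2R)-3-[(tert-butyldimethylsilyl)oxy]-2-methylpropanoate
Product: 4 (2R)-3-[(tert-butyldimethylsilyl)oxy]-2-methylpropanal
Conditions: i-Bu2AlH (1.05 equiv), CH2Cl2, −78 °C; aq. potassium sodium tartrate
Reagents that add atoms: none
Why: Partial ester reduction stops at the aluminium hemiacetal at low temperature and should release the α-chiral aldehyde on work-up without epimerisation.

**Step 3**
Reactants: 4 (2R)-3-[(tert-butyldimethylsilyl)oxy]-2-methylpropanal; 5 propyltriphenylphosphonium bromide; 6 iodine
Product: 7 tert-butyl{[(2S,3Z)-4-iodo-2-methylhex-3-en-1-yl]oxy}dimethylsilane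
Conditions: 5, n-BuLi, THF, 0 °C; I2, −78 °C; NaN(SiMe3)2, −20 °C; then 4, −78 °C → rt
Reagents that add atoms: propyltriphenylphosphonium bromide CCC[P+](c1ccccc1)(c1ccccc1)c1ccccc1.[Br-]; iodine II
Why: Stork–Zhao olefination with the α-iodo ylide should give the (Z)-iodoalkene (iodine cis to the carbon that bears the stereocentre) under kinetic control, which fixes the C2=C3 geometry that the five-membered ring needs.

**Step 4**
Reactants: 7 tert-butyl{[(2S,3Z)-4-iodo-2-methylhex-3-en-1-yl]oxy}dimethylsilane
Product: 8 (2S,3Z)-4-iodo-2-methylhex-3-en-1-ol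
Conditions: camphorsulfonic acid (10 mol %), MeOH/CH2Cl2, 0 °C
Reagents that add atoms: none
Why: Acid-catalysed methanolysis removes the primary silyl ether and does not touch the vinyl iodide.

**Step 5**
Reactants: 8 (2S,3Z)-4-iodo-2-methylhex-3-en-1-ol
Product: 9 (2S,3Z)-4-iodo-2-methylhex-3-enal
Conditions: Dess–Martin periodinane, CH2Cl2, 0 °C → rt; crude aldehyde used at once
Reagents that add atoms: none
Why: Dess–Martin oxidation under near-neutral conditions gives the β,γ-unsaturated α-chiral aldehyde, which is carried on directly to avoid epimerisation or conjugation.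

**Step 6**
Reactants: 9 (2S,3Z)-4-iodo-2-methylhex-3-enal; 10 2-(triphenylphosphoranylidene)butanal
Product: 11 (2E,4R,5Z)-2-ethyl-6-iodo-4-methylocta-2,5-dienal
Conditions: PhMe, 60 °C
Reagents that add atoms: 2-(triphenylphosphoranylidene)butanal CCC(C=O)=P(c1ccccc1)(c1ccccc1)c1ccccc1
Why: Wittig reaction with a stabilised formyl ylide runs without added base and should give the (E)-2-ethyl enal, which sets the C7=C7a geometry.

**Step 7**
Reactants: 11 (2E,4R,5Z)-2-ethyl-6-iodo-4-methylocta-2,5-dienal; 10 2-(triphenylphosphoranylidene)butanal
Product: 12 (2E,4E,6R,7Z)-2,4-diethyl-8-iodo-6-methyldeca-2,4,7-trienal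
Conditions: PhMe, 100 °C
Reagents that add atoms: 2-(triphenylphosphoranylidene)butanal CCC(C=O)=P(c1ccccc1)(c1ccccc1)c1ccccc1
Why: A second Wittig reaction with the same stabilised ylide should give the (E,E)-dienal, which sets the C5=C6 geometry with the ethyl group on the inner side of the later diene.

**Step 8**
Reactants: 12 (2E,4E,6R,7Z)-2,4-diethyl-8-iodo-6-methyldeca-2,4,7-trienal; 13 diethyl benzylphosphonate
Product: 14 [(1E,3E,5E,7R,8Z)-3,5-diethyl-9-iodo-7-methylundeca-1,3,5,8-tetraen-1-yl]benzene
Conditions: 13, NaN(SiMe3)2, THF, −78 °C; then 12, −78 → 0 °C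
Reagents that add atoms: diethyl benzylphosphonate CCOP(=O)(Cc1ccccc1)OCC
Why: Horner–Wadsworth–Emmons reaction of the preformed benzylphosphonate anion should give the (E)-styrene, since addition to the aldehyde at −78 °C outruns vinylogous deprotonation.

**Step 9**
Reactants: 14 [(1E,3E,5E,7R,8Z)-3,5-diethyl-9-iodo-7-methylundeca-1,3,5,8-tetraen-1-yl]benzene; 15 2-bromo-N-methoxy-N-methylacetamide
Product: 16 (3Z,5S,6E,8E,10E)-3,7,9-triethyl-N-methoxy-N,5-dimethyl-11-phenylundeca-3,6,8,10-tetraenamide
Conditions: 15, Zn dust (Me3SiCl-activated), THF, rt; then 14, Pd(PPh3)4 (5 mol %), 55 °C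
Reagents that add atoms: 2-bromo-N-methoxy-N-methylacetamide CON(C)C(=O)CBr
Why: Pd-catalysed cross-coupling of an alkenyl iodide with a Reformatsky-type zinc amide enolate (Negishi-type α-alkenylation) should join C3 to the future C3a with retention of the Z geometry.

**Step 10**
Reactants: 16 (3Z,5S,6E,8E,10E)-3,7,9-triethyl-N-methoxy-N,5-dimethyl-11-phenylundeca-3,6,8,10-tetraenamide; 17 1,1-dibromoethane
Product: 18 (5Z,7S,8E,10E,12E)-2,2-dibromo-5,9,11-triethyl-7-methyl-13-phenyltrideca-5,8,10,12-tetraen-3-one
Conditions: 17, LiN(i-Pr)2, THF/Et2O, −100 °C; then 16, −100 °C; AcOH quench at −100 °C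
Reagents that add atoms: 1,1-dibromoethane CC(Br)Br
Why: Acylation of a lithium carbenoid by an N-methoxy-N-methylamide gives a chelated adduct that cannot add a second time and should release the α,α-dibromo ketone on cold acidic quench.

**Step 11**
Reactants: 18 (5Z,7S,8E,10E,12E)-2,2-dibromo-5,9,11-triethyl-7-methyl-13-phenyltrideca-5,8,10,12-tetraen-3-one
Product: 20 (1S,3aS,5R,6R,8aR)-5-bromo-3,6,8-triethyl-1,5-dimethyl-6-[(E)-2-phenylethenyl]-1,5,6,8a-tetrahydroazulen-4(3aH)-one, via bromo-oxyallyl cation 19 (not isolated)
Conditions: Et3N (1.5 equiv), (CF3)2CHOH/CH2Cl2, high dilution, −20 °C → rt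
Reagents that add atoms: none
Why: Proposed new method: Deprotonation of the doubly activated CH2 and loss of bromide give the vinyl-conjugated bromo-oxyallyl cation 19 (W-shaped, bromine anti to the oxido oxygen), whose termini C3a and C4 add suprafacially to the termini C7a and C5 of the s-cis (E,E)-diene and so close the cyclopentene (through the three-atom tether) and the cycloheptenone together; the cation should attack the diene face anti to the C1 methyl group (allylic 1,3-strain holds C1–H in the diene plane) through the extended transition state that keeps the C–O unit away from the C7 ethyl group, which places the C4 methyl cis to the C5 ethyl group and bromine cis to the styryl group. The closest known reaction type is the base-induced generation of α-halo oxyallyl cations from α,α-dihalo ketones in fluorinated alcohols and their inter- and intramolecular (4+3) cycloadditions with dienes, not yet shown for an open-chain cation that meets a fully substituted diene terminus.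

**Step 12**
Reactants: 20 (1S,3aS,5R,6R,8aR)-5-bromo-3,6,8-triethyl-1,5-dimethyl-6-[(E)-2-phenylethenyl]-1,5,6,8a-tetrahydroazulen-4(3aH)-one; 21 potassium hydroxide
Product: 24 (1S,3aS,4S,5R,7aR)-3,5,7-triethyl-1,4-dimethyl-5-[(E)-2-phenylethenyl]-3a,4,5,7a-tetrahydro-1H-indene-4-carboxylic acid, via dienolate 22 (not isolated), via cyclopropanone 23 (not isolated)
Conditions: KOH (3 equiv), THF/H2O 3:1, 0 °C → rt; then 1 M HCl
Reagents that add atoms: potassium hydroxide [K+].[OH-]
Why: KOH removes the only enolisable hydrogen of 20 (C3a–H, activated by the ketone and by the C2=C3 alkene) to give dienolate 22, whose C3a attacks C4 from the side opposite to the axial, π-aligned C–Br bond (3-exo-tet closure, 1,3-elimination of bromide) to form cyclopropanone 23; this new C3a–C4 bond is the one that closes the six-membered ring. Hydroxide then adds to the strained carbonyl and the C(=O)–C3a bond breaks, because only this cleavage gives an allyl-stabilised carbanion, so the carbonyl carbon leaves the ring as the carboxylate on C4 and the seven-membered ring has contracted to the cyclohexene. The closest known reaction type is the Favorskii ring contraction of 2-halocycloalkanones to cycloalkanecarboxylic acids, used here as the second half of a (4+3) cycloaddition/ring contraction sequence that stands in for a Diels–Alder reaction. C4 is set by inversion at the C–Br carbon, which leaves its methyl group cis to the C5 ethyl group and the carboxyl group cis to the styryl group. C3a is set when the carbanion is protonated on the face from which the carboxyl carbon departs (by the new acid or by water held there), which is also the face anti to the now axial C4 methyl group and should give the trans ring fusion. The step needs regioselective ring opening and is indifferent to the C3a configuration and to double-bond migration in 20, since all enol forms of this β,γ-unsaturated ketone pass through the same dienolate; both follow from the C2=C3 alkene next to C3a.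

**Compound list**

1 | methyl (2R)-3-hydroxy-2-methylpropanoate | COC(=O)[C@H](C)CO | starting material
2 | tert-butyl(chloro)dimethylsilane | CC(C)(C)[Si](C)(C)Cl | starting material
3 | methyl (2R)-3-[(tert-butyldimethylsilyl)oxy]-2-methylpropanoate | COC(=O)[C@H](C)CO[Si](C)(C)C(C)(C)C | intermediate
4 | (2R)-3-[(tert-butyldimethylsilyl)oxy]-2-methylpropanal | O=C[C@H](C)CO[Si](C)(C)C(C)(C)C | intermediate
5 | propyltriphenylphosphonium bromide | CCC[P+](c1ccccc1)(c1ccccc1)c1ccccc1.[Br-] | starting material
6 | iodine | II | starting material
7 | tert-butyl{[(2S,3Z)-4-iodo-2-methylhex-3-en-1-yl]oxy}dimethylsilane | CC/C(I)=C/[C@H](C)CO[Si](C)(C)C(C)(C)C | intermediate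
8 | (2S,3Z)-4-iodo-2-methylhex-3-en-1-ol | CC/C(I)=C/[C@H](C)CO | intermediate
9 | (2S,3Z)-4-iodo-2-methylhex-3-enal | CC/C(I)=C/[C@H](C)C=O | intermediate
10 | 2-(triphenylphosphoranylidene)butanal | CCC(C=O)=P(c1ccccc1)(c1ccccc1)c1ccccc1 | starting material
11 | (2E,4R,5Z)-2-ethyl-6-iodo-4-methylocta-2,5-dienal | CC/C(I)=C/[C@H](C)/C=C(\CC)C=O | intermediate
12 | (2E,4E,6R,7Z)-2,4-diethyl-8-iodo-6-methyldeca-2,4,7-trienal | CC/C(I)=C/[C@H](C)/C=C(CC)/C=C(\CC)C=O | intermediate
13 | diethyl benzylphosphonate | CCOP(=O)(Cc1ccccc1)OCC | starting material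
14 | [(1E,3E,5E,7R,8Z)-3,5-diethyl-9-iodo-7-methylundeca-1,3,5,8-tetraen-1-yl]benzene | CC/C(I)=C/[C@H](C)/C=C(CC)/C=C(CC)/C=C/c1ccccc1 | intermediate
15 | 2-bromo-N-methoxy-N-methylacetamide | CON(C)C(=O)CBr | starting material
16 | (3Z,5S,6E,8E,10E)-3,7,9-triethyl-N-methoxy-N,5-dimethyl-11-phenylundeca-3,6,8,10-tetraenamide | CON(C)C(=O)C/C(CC)=C\[C@H](C)/C=C(CC)/C=C(CC)/C=C/c1ccccc1 | intermediate
17 | 1,1-dibromoethane | CC(Br)Br | starting material
18 | (5Z,7S,8E,10E,12E)-2,2-dibromo-5,9,11-triethyl-7-methyl-13-phenyltrideca-5,8,10,12-tetraen-3-one | CC(Br)(Br)C(=O)C/C(CC)=C\[C@H](C)/C=C(CC)/C=C(CC)/C=C/c1ccccc1 | intermediate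
19 | bromo-oxyallyl cation (zwitterion) formed from 18 by loss of HBr | C/C(Br)=C(\[O-])[CH+]/C(CC)=C\[C@H](C)/C=C(CC)/C=C(CC)/C=C/c1ccccc1 | intermediate
20 | (1S,3aS,5R,6R,8aR)-5-bromo-3,6,8-triethyl-1,5-dimethyl-6-[(E)-2-phenylethenyl]-1,5,6,8a-tetrahydroazulen-4(3aH)-one | CCC1=C[C@](/C=C/c2ccccc2)(CC)[C@@](C)(Br)C(=O)[C@@H]2C(CC)=C[C@H](C)[C@@H]12 | intermediate
21 | potassium hydroxide | [K+].[OH-] | starting material
22 | potassium dienolate of 20 (enolate C(O−)=C3a conjugated with C2=C3) | CCC1=C[C@](/C=C/c2ccccc2)(CC)[C@@](C)(Br)C([O-])=C2C(CC)=C[C@H](C)[C@@H]12.[K+] | intermediate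
23 | cyclopropanone intermediate (C=O bridging C3a and C4 of the target skeleton, C4 methyl cis to C5 ethyl) | CCC1=C[C@](/C=C/c2ccccc2)(CC)[C@@]3(C)C(=O)[C@]32C(CC)=C[C@H](C)[C@@H]12 | intermediate
24 | (1S,3aS,4S,5R,7aR)-3,5,7-triethyl-1,4-dimethyl-5-[(E)-2-phenylethenyl]-3a,4,5,7a-tetrahydro-1H-indene-4-carboxylic acid | CCC1=C[C@](/C=C/c2ccccc2)(CC)[C@@](C)(C(=O)O)[C@@H]2C(CC)=C[C@H](C)[C@@H]12 | target

**Totals**

Total step count: 12. Longest linear sequence: 12 steps (1 → 24).

**Steps most likely to fail**

Step 11 (proposed new method). The free cation may lose a proton from its methyl group, be captured by the fluoro alcohol, or undergo 4π-electrocyclisation along the vinyl-conjugated system. The second bond may also close through oxygen or at the wrong diene carbon ((3+2) products), or the addition may show poor facial or extended/compact selectivity. Fallback, setting out from 16 and coming back at 20: the amide enolate (LiN(i-Pr)2, THF, −78 °C) would be brominated with CBr4 to give the α-bromo amide F1 (16 with Br on the CH2 between C=O and the alkene, both epimers). Addition of 1,1-dibromoethyllithium as in step 10 would give tribromo ketone F2 (18 with a third Br on that carbon). The oxyallyl unit would then be generated reductively and metal-bound with Fe2(CO)9 in benzene at 50 °C. This is the known diiron nonacarbonyl-mediated (4+3) cycloaddition of polybromo ketones with open-chain 1,3-dienes; it needs no base and avoids a free, strongly electrophilic cation. It should give 20.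

Step 12. The allylic carbanion may be protonated at C2 (migration of the ring alkene) or on the wrong face (cis ring fusion). In the aqueous medium the bromide may also ionise before ring closure, with loss of the inversion at C4. Fallback, setting out from 20 and coming back at 24: (1-ethoxyvinyl)lithium with CeCl3 (THF, −78 °C) would add irreversibly to the ketone from the face anti to the C–Br bond. On warming, the alkoxide should undergo the known organometallic-induced quasi-Favorskii (semibenzilic) shift, in which C3a migrates from the carbonyl carbon to C4 with retention and inversion at C4 and never becomes a carbanion. This would give the 1-ethoxyvinyl ketone F3 (24 with C(=O)C(OEt)=CH2 in place of CO2H). Mild acid (1 M HCl, THF) would give the 1,2-diketone F4 (24 with C(=O)C(=O)CH3 in place of CO2H), and H2O2/NaOH would cleave it to 24.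

Step 10. The basic carbenoid may take a proton from the acidic CH2 between the amide and the alkene instead of adding, or may decompose thermally before it is acylated. Fallback, setting out from 16 and coming back at 18: i-Bu2AlH (THF, −78 °C) would reduce the amide to the aldehyde F5 ((3Z,5S,6E,8E,10E)-3,7,9-triethyl-5-methyl-11-phenylundeca-3,6,8,10-tetraenal). The more electrophilic aldehyde should take up 1,1-dibromoethyllithium at −100 °C to give the carbinol F6 (18 with CH(OH) in place of C=O, both epimers), and Dess–Martin oxidation would return 18.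

**Further compounds**

F1 | step 11 | α-bromo amide: 16 with Br on the CH2 between C=O and the alkene (both epimers) | CON(C)C(=O)C(Br)/C(CC)=C\[C@H](C)/C=C(CC)/C=C(CC)/C=C/c1ccccc1
F2 | step 11 | tribromo ketone: 18 with a third Br on the CH2 between C=O and the alkene (both epimers) | CC(Br)(Br)C(=O)C(Br)/C(CC)=C\[C@H](C)/C=C(CC)/C=C(CC)/C=C/c1ccccc1
F3 | step 12 | 1-ethoxyvinyl ketone: 24 with C(=O)C(OEt)=CH2 in place of CO2H | CCC1=C[C@](/C=C/c2ccccc2)(CC)[C@@](C)(C(=O)C(=C)OCC)[C@@H]2C(CC)=C[C@H](C)[C@@H]12
F4 | step 12 | 1,2-diketone: 24 with C(=O)C(=O)CH3 in place of CO2H | CCC1=C[C@](/C=C/c2ccccc2)(CC)[C@@](C)(C(=O)C(C)=O)[C@@H]2C(CC)=C[C@H](C)[C@@H]12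
F5 | step 10 | (3Z,5S,6E,8E,10E)-3,7,9-triethyl-5-methyl-11-phenylundeca-3,6,8,10-tetraenal | O=CC/C(CC)=C\[C@H](C)/C=C(CC)/C=C(CC)/C=C/c1ccccc1
F6 | step 10 | carbinol: 18 with CH(OH) in place of C=O (both epimers) | CC(Br)(Br)C(O)C/C(CC)=C\[C@H](C)/C=C(CC)/C=C(CC)/C=C/c1ccccc1
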